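**Remark on the chemistry:** the target has no stereocentre. Flavanone 14 is formed as a racemate and its single stereocentre (C2) is erased in step 9. All phenols are carried as methoxymethyl ethers.

## Analysis of the target

Compound 17 is a flavonol: ring A (C4a, C5, C6, C7, C8, C8a) is fused through C4a–C8a to the 4-pyranone ring C (O1, C2, C3, C4), and C2 carries ring B, a 4-hydroxyphenyl group. Hydroxyls sit on C3, C5, C7 and C4′, and C8 carries a 2-methylbut-3-en-2-yl (1,1-dimethylallyl) group. There is no stereocentre and no configurable double bond, so every selectivity question is one of regiochemistry or chemoselectivity. The sensitive parts are the terminal vinyl group on a quaternary carbon next to the C7 hydroxyl and the free 3-hydroxy-4-pyranone with its three phenols. The vinyl group forbids hydrogenolysis, halogen or epoxidising oxidants and strong acid (which would close a dihydrofuran from O7); the free flavonol is oxidised by air in base and should be unmasked last. The difficulty is twofold. A tertiary alkyl group must sit on C8 between O7 and O8a, where electrophilic prenylation of a 1,3,5-trioxygenated ring delivers the linear isomer and cannot tell C8 from C6. The two oxygens ortho to C4a (O5 and O8a) must also be told apart, because closing ring C through O5 would put the side chain on C6. The strategy rests on the oxygenation pattern of ring A: C5, C7 and C8a carry oxygen while C4a, C6 and C8 do not, which is the alternation of a folded poly-β-carbonyl chain. Read that way, C8 is a chain methylene that can carry the tert-alkyl group before the ring exists, C8a is the chain terminus at the acid oxidation level, and C4a is the methylene that bears the cinnamoyl carbonyl C4.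

## Retrosynthetic reasoning

**Unmasking.** Target 17 is traced to its tris(methoxymethyl) ether 16. One kind of acetal on O5, O7 and O4′ allows a single mild acidic release at the end. Acetals are preferred to silyl ethers on ring A because ring C is closed with acetate in hot ethanol, which strips aryl silyl ethers ortho or para to a carbonyl and would free O5 before the regiochemistry is secured.

**C3–O bond.** Flavonol 16 is cut at the C3 hydroxyl to flavone 15. The oxygen is introduced by C3 deprotonation, borylation and oxidation. An epoxidising oxidant would also attack the vinyl group, and oxidative closure of a chalcone with a second ortho oxygen substituent tends to give aurones.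

**C2=C3 and O1–C2.** Flavone 15 is traced to flavanone 14 by removing the unsaturation, and 14 to chalcone 13 by cutting the O1–C2 bond (oxa-Michael in the forward sense). In 13 only O8a is free, so ring closure can only give the 8-substituted chromanone.

**Differentiation of O5 and O8a.** Chalcone 13 is traced to triol 12 by removing the acetals on O5 and O7. The forward step relies on sterics: O8a lies between the quaternary carbon and the acyl group and is hydrogen-bonded to the carbonyl, whereas O5 has a hydrogen as its second neighbour.

**Key disconnection, C4a–C8a.** Cutting this bond in 12 unravels ring A into the methyl 3,5,7-trioxo ester 11, which is stored as its lactone, pyranone 10. No aromatic substitution is then needed: the side chain is already on the chain carbon that becomes C8, and the chain order fixes every ring position. The forward reaction has to open the lactone with alkoxide, fold in the Claisen and not the aldol sense, and leave the enone untouched.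

**C4–C4a bond.** Pyranone 10 is cut between the side-chain methylene (future C4a) and the ketone carbonyl (C4), giving methylpyranone 5 and Weinreb amide 9. An amide is preferred to an ester because the tetrahedral adduct persists until work-up. The acidic product then cannot quench unreacted dianion, and conjugate addition to the cinnamoyl unit is disfavoured.

**Amide 9.** The alkene of 9 is cut to aldehyde 7 and phosphonate 8; 7 comes from phenol 6 by acetalisation.

**C3–quaternary carbon bond.** Pyranone 5 is traced through a [3,3] shift to the 4-O-prenyl ether 3. The shift inverts the allyl unit, so the tertiary carbon is delivered to C3 and the former ether carbon becomes the terminal vinyl carbon, which direct alkylation would not do. The freed enol is trapped as enol acetate 4 so that it cannot react on. Ether 3 comes from pyranone 1 and alcohol 2 by O-selective etherification.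

## Alternatives that were turned down

**Alternative 1:** Ring A is built around the quaternary carbon by a Danheiser benzannulation, cutting C8a–C8, C6–C7 and C4a–C8a. Heating cyclobutenone A3 with siloxyalkyne A2 would give a vinylketene, which adds the alkyne, reopens and electrocyclises to phenol A1.
- For: the regiochemistry is complete by construction, and A1 is free only at O8a, exactly the oxygen that must become O1. On the O5/O8a question this alternative is stronger than the chosen route, which must rely on steric discrimination in step 7.
- Against: A2 has a quaternary propargylic carbon and needs several steps of ynolate chemistry, and both alkyne termini are bulky, which slows the ketene [2+2] addition. A3 is a labile partner. A1 contains none of C4, C3 or C2, so C-acylation at C4a between two oxygens and the whole of steps 8 to 11 would still follow.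
- Comparison: the chosen fold delivers ring A with the C4a–C4 bond and the full chalcone skeleton in one step from a pyranone made in four steps, which is what it offers in place of the built-in differentiation.

**Alternative 2:** Ring C is closed at C3–C4 by a carbene-catalysed crossed benzoin reaction. A thiazolium-derived carbene would convert the aromatic aldehyde of dialdehyde A5 into its Breslow intermediate, which adds to the aliphatic aldehyde to give dihydroflavonol A4 as a diastereomer mixture.
- For: the C3 hydroxyl arrives with the ring, so neither a dehydrogenation nor a separate C3 oxidation is needed; one oxidation of A4 gives the flavonol. On the ring C endgame it is stronger than steps 9 and 10.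
- Against: A5 presupposes a ring-A aldehyde with the tert-alkyl group on C8 and differentiated oxygens, so the central problem is left unsolved. O8a, flanked by the quaternary carbon and the formyl group, would have to be alkylated at a secondary benzylic α-carbonyl centre. The carbene is expected to attack the unhindered aliphatic aldehyde first, and a Breslow intermediate with an α-aryloxy group can expel the aryloxide, breaking the O1–C2 bond.
- Comparison: the chosen route spends two more steps on ring C but uses them on well-behaved flavonoid transformations, and puts its key step on ring A.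

**Alternative 3:** An aryne inserts into a carboxylic acid, cutting C5–O and C4a–C4. Fluoride would generate the C4a–C5 aryne from silyl triflate A7; the carboxylate of acid A8 adds at C5 (distal to the alkoxy group on C8a) and the C4a aryl anion takes the acyl group, giving ketone A6.
- For: the acyl group and O5 are installed in one step with regiochemistry set by aryne polarisation, O5 is distinguished from O8a, and the C3 oxygen is carried from the start as the allyl ether. On C3 oxygenation it is stronger than the chosen route.
- Against: A7 is a benzene substituted at five of six positions, and making it requires placing the tert-alkyl group on a trioxygenated ring (the same problem) plus ortho-silylation and triflation. In A6 the free hydroxyl is on C5, whereas ring closure needs O8a, which is locked as an acetal of the same kind as that on O7. A protecting-group exchange with a difficult selective unmasking would follow.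
- Comparison: the chosen route is shorter to the differentiated ring A and needs no exchange of protecting groups; it pays with a late C3 oxidation.

Key step: step 6

## Route

**Step 1**
Reactants: 1 4-hydroxy-6-methyl-2H-pyran-2-one (triacetic acid lactone); 2 3-methylbut-2-en-1-ol (prenol)
Product: 3 6-methyl-4-[(3-methylbut-2-en-1-yl)oxy]-2H-pyran-2-one
Conditions: PPh3, DIAD, THF, 0 °C to rt
Reagents that add atoms: none
Why: Mitsunobu etherification of the acidic 4-hydroxypyranone with a primary allylic alcohol; displacement of the oxyphosphonium ion by O4 avoids the C3-alkylation that accompanies carbonate and allyl halide conditions.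

**Step 2**
Reactants: 3 6-methyl-4-[(3-methylbut-2-en-1-yl)oxy]-2H-pyran-2-one
Product: 5 4-hydroxy-6-methyl-3-(2-methylbut-3-en-2-yl)-2H-pyran-2-one, via enol acetate 4 (not isolated)
Conditions: Ac2O, NaOAc, 140 °C; then MeOH, Et3N, rt
Reagents that add atoms: none
Why: Claisen rearrangement ([3,3] shift) of the allyl vinyl ether O4–C4=C3 delivers the dimethyl-substituted allyl terminus to C3 and creates the quaternary carbon with its vinyl group. Acetic anhydride caps the freed enol as 4 at once, which blocks the abnormal Claisen shift and addition of O4 to the vinyl group; the activated enol acetate is then cleaved by methanol.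

**Step 3**
Reactants: 6 4-hydroxybenzaldehyde
Product: 7 4-(methoxymethoxy)benzaldehyde
Conditions: MOMCl, iPr2NEt, CH2Cl2, 0 °C to rt
Reagents that add atoms: chloromethyl methyl ether, COCCl
Why: O-alkylation of the phenol with an α-chloro ether under amine base (acetal protection); the methoxymethyl ether tolerates the amide bases and alkoxides of steps 4 to 6.

**Step 4**
Reactants: 7 4-(methoxymethoxy)benzaldehyde; 8 diethyl [2-(methoxy(methyl)amino)-2-oxoethyl]phosphonate
Product: 9 (E)-N-methoxy-3-[4-(methoxymethoxy)phenyl]-N-methylprop-2-enamide
Conditions: NaH, THF, 0 °C to rt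
Reagents that add atoms: none
Why: Horner–Wadsworth–Emmons olefination with a stabilised amide phosphonate; the reversible addition step leads to the (E)-alkene.

**Step 5**
Reactants: 5 4-hydroxy-6-methyl-3-(2-methylbut-3-en-2-yl)-2H-pyran-2-one; 9 (E)-N-methoxy-3-[4-(methoxymethoxy)phenyl]-N-methylprop-2-enamide
Product: 10 4-hydroxy-3-(2-methylbut-3-en-2-yl)-6-[(E)-4-(4-(methoxymethoxy)phenyl)-2-oxobut-3-enyl]-2H-pyran-2-one
Conditions: LiN(iPr)2 (2.2 equiv), THF, −78 °C; then 9, −78 to −20 °C; 1 M HCl work-up
Reagents that add atoms: none
Why: Two equivalents of amide base give the dianion of the 6-methylpyranone (oxide at O4, carbanion at the methyl carbon), as known for the parent lactone. Its carbon terminus adds 1,2 to the Weinreb amide (acylation of a dianion), and the chelated tetrahedral adduct survives until work-up, so the acidic product cannot quench the dianion.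

**Step 6**
Reactants: 10 4-hydroxy-3-(2-methylbut-3-en-2-yl)-6-[(E)-4-(4-(methoxymethoxy)phenyl)-2-oxobut-3-enyl]-2H-pyran-2-one
Product: 12 (E)-1-[2,4,6-trihydroxy-3-(2-methylbut-3-en-2-yl)phenyl]-3-[4-(methoxymethoxy)phenyl]prop-2-en-1-one, via magnesium-chelated methyl triketo ester 11 (not isolated)
Conditions: Mg(OMe)2 (8 equiv), MeOH, 65 °C; inverse quench into 1 M HCl, 0 °C
Reagents that add atoms: none
Why: Methoxide from Mg(OMe)2 adds to the lactone carbonyl of 10 and opens the ring to the methyl 3,5,7-trioxo ester 11, held as a magnesium β-dicarbonyl chelate. The methylene between the cinnamoyl ketone and the next ketone (future C4a) then attacks the ester carbonyl (future C8a) in a 6-(enolendo)-exo-trig Claisen condensation; loss of methoxide gives a cyclohexane-1,3,5-trione that enolises to aromatic ring A, which makes the closure irreversible. The closest known reaction type is the magnesium methoxide cyclisation of 6-(2-oxoalkyl)-4-hydroxy-2-pyranones and the corresponding 3,5,7-triketo esters to acylphloroglucinols, the chemical model of chalcone synthase. The selectivity needed is Claisen against aldol folding and against reclosure to oxygen heterocycles: magnesium chelation keeps the dicarbonyl units enolised and the ester activated close to C4a, whereas the aldol mode would need the carbon bearing the tert-alkyl group as nucleophile and would create a quaternary ring carbon that cannot aromatise without decarboxylation. The position of the side chain is not decided in this step, because it already sits on the chain carbon that becomes C8. Methoxide addition to the enone and oxa-Michael closures are reversible and drain into the aromatic product; as a magnesium polyphenoxide the chalcone should not close to a flavanone, and the inverse quench passes quickly through the pH range in which a mono-phenoxide would cyclise. One ring (ring A) and one skeletal bond (C4a–C8a) are formed, no stereocentre is created, and the (E)-alkene is carried through unchanged.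

**Step 7**
Reactants: 12 (E)-1-[2,4,6-trihydroxy-3-(2-methylbut-3-en-2-yl)phenyl]-3-[4-(methoxymethoxy)phenyl]prop-2-en-1-one
Product: 13 (E)-1-[2-hydroxy-4,6-bis(methoxymethoxy)-3-(2-methylbut-3-en-2-yl)phenyl]-3-[4-(methoxymethoxy)phenyl]prop-2-en-1-one
Conditions: MOMCl (2.2 equiv), iPr2NEt, CH2Cl2, −20 to 0 °C
Reagents that add atoms: chloromethyl methyl ether, COCCl
Why: Amine-base acetalisation of phenols; the hydroxyl para to the carbonyl (future O7, most acidic) and the ortho hydroxyl with a hydrogen as second neighbour (future O5) react. The hydroxyl between the quaternary carbon and the acyl group (future O8a) is shielded on both sides and stays in the hydrogen bond to the carbonyl.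

**Step 8**
Reactants: 13 (E)-1-[2-hydroxy-4,6-bis(methoxymethoxy)-3-(2-methylbut-3-en-2-yl)phenyl]-3-[4-(methoxymethoxy)phenyl]prop-2-en-1-one
Product: 14 5,7-bis(methoxymethoxy)-2-[4-(methoxymethoxy)phenyl]-8-(2-methylbut-3-en-2-yl)chroman-4-one (racemic)
Conditions: NaOAc, EtOH, 78 °C
Reagents that add atoms: none
Why: Base-mediated intramolecular oxa-Michael addition (chalcone to flavanone isomerisation) through the only free phenol, which closes ring C with the side chain on C8; the twisted, doubly ortho-substituted aryl ketone favours the closed form. The new stereocentre C2 forms as a racemate and is removed in step 9.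

**Step 9**
Reactants: 14 5,7-bis(methoxymethoxy)-2-[4-(methoxymethoxy)phenyl]-8-(2-methylbut-3-en-2-yl)chroman-4-one (racemic)
Product: 15 5,7-bis(methoxymethoxy)-2-[4-(methoxymethoxy)phenyl]-8-(2-methylbut-3-en-2-yl)-4H-chromen-4-one
Conditions: DDQ, 1,4-dioxane, 100 °C
Reagents that add atoms: none
Why: Quinone dehydrogenation of a chroman-4-one to the chromen-4-one by hydride abstraction from C2 (benzylic and α to oxygen) and loss of the C3 proton. The side chain has no allylic hydrogen and the acetals are inert to the quinone.

**Step 10**
Reactants: 15 5,7-bis(methoxymethoxy)-2-[4-(methoxymethoxy)phenyl]-8-(2-methylbut-3-en-2-yl)-4H-chromen-4-one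
Product: 16 3-hydroxy-5,7-bis(methoxymethoxy)-2-[4-(methoxymethoxy)phenyl]-8-(2-methylbut-3-en-2-yl)-4H-chromen-4-one
Conditions: LiN(iPr)2, THF, −78 °C; B(OMe)3, −78 to 0 °C; then AcOH, 30% H2O2, 0 °C
Reagents that add atoms: hydrogen peroxide, OO
Why: C3 lithiation of the flavone by a lithium amide, borylation and oxidative conversion of C–B into C–O, a known route from flavones to flavonols. The peroxide is consumed by the borate at 0 °C and should not epoxidise the unactivated vinyl group, as a dioxirane would.

**Step 11**
Reactants: 16 3-hydroxy-5,7-bis(methoxymethoxy)-2-[4-(methoxymethoxy)phenyl]-8-(2-methylbut-3-en-2-yl)-4H-chromen-4-one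
Product: 17 3,5,7-trihydroxy-2-(4-hydroxyphenyl)-8-(2-methylbut-3-en-2-yl)-4H-chromen-4-one (CNP0284048.0)
Conditions: 3 M HCl (aq), MeOH, 45 °C
Reagents that add atoms: none
Why: Acid-catalysed methanolysis of the three aryl methoxymethyl acetals through oxocarbenium ions. The monosubstituted alkene is protonated far more slowly than the acetals are cleaved, so dilute acid at moderate temperature should leave the 1,1-dimethylallyl group intact.

## Compound list

1 | 4-hydroxy-6-methyl-2H-pyran-2-one (triacetic acid lactone) | Cc1cc(O)cc(=O)o1 | starting material
2 | 3-methylbut-2-en-1-ol (prenol) | CC(C)=CCO | starting material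
3 | 6-methyl-4-[(3-methylbut-2-en-1-yl)oxy]-2H-pyran-2-one | Cc1cc(OCC=C(C)C)cc(=O)o1 | intermediate
4 | 6-methyl-3-(2-methylbut-3-en-2-yl)-2-oxo-2H-pyran-4-yl acetate (not isolated) | C=CC(C)(C)c1c(OC(C)=O)cc(C)oc1=O | intermediate
5 | 4-hydroxy-6-methyl-3-(2-methylbut-3-en-2-yl)-2H-pyran-2-one | C=CC(C)(C)c1c(O)cc(C)oc1=O | intermediate
6 | 4-hydroxybenzaldehyde | O=Cc1ccc(O)cc1 | starting material
7 | 4-(methoxymethoxy)benzaldehyde | COCOc1ccc(C=O)cc1 | intermediate
8 | diethyl [2-(methoxy(methyl)amino)-2-oxoethyl]phosphonate | CCOP(=O)(CC(=O)N(C)OC)OCC | starting material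
9 | (E)-N-methoxy-3-[4-(methoxymethoxy)phenyl]-N-methylprop-2-enamide | CON(C)C(=O)/C=C/c1ccc(OCOC)cc1 | intermediate
10 | 4-hydroxy-3-(2-methylbut-3-en-2-yl)-6-[(E)-4-(4-(methoxymethoxy)phenyl)-2-oxobut-3-enyl]-2H-pyran-2-one | C=CC(C)(C)c1c(O)cc(CC(=O)/C=C/c2ccc(OCOC)cc2)oc1=O | intermediate
11 | methyl (E)-9-[4-(methoxymethoxy)phenyl]-2-(2-methylbut-3-en-2-yl)-3,5,7-trioxonon-8-enoate (formed as its magnesium chelate, not isolated) | COC(=O)C(C(C)(C)C=C)C(=O)CC(=O)CC(=O)/C=C/c1ccc(OCOC)cc1 | intermediate
12 | (E)-1-[2,4,6-trihydroxy-3-(2-methylbut-3-en-2-yl)phenyl]-3-[4-(methoxymethoxy)phenyl]prop-2-en-1-one | C=CC(C)(C)c1c(O)cc(O)c(C(=O)/C=C/c2ccc(OCOC)cc2)c1O | intermediate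
13 | (E)-1-[2-hydroxy-4,6-bis(methoxymethoxy)-3-(2-methylbut-3-en-2-yl)phenyl]-3-[4-(methoxymethoxy)phenyl]prop-2-en-1-one | C=CC(C)(C)c1c(OCOC)cc(OCOC)c(C(=O)/C=C/c2ccc(OCOC)cc2)c1O | intermediate
14 | 5,7-bis(methoxymethoxy)-2-[4-(methoxymethoxy)phenyl]-8-(2-methylbut-3-en-2-yl)chroman-4-one (racemic) | C=CC(C)(C)c1c(OCOC)cc(OCOC)c2c1OC(c1ccc(OCOC)cc1)CC2=O | intermediate
15 | 5,7-bis(methoxymethoxy)-2-[4-(methoxymethoxy)phenyl]-8-(2-methylbut-3-en-2-yl)-4H-chromen-4-one | C=CC(C)(C)c1c(OCOC)cc(OCOC)c2c(=O)cc(-c3ccc(OCOC)cc3)oc12 | intermediate
16 | 3-hydroxy-5,7-bis(methoxymethoxy)-2-[4-(methoxymethoxy)phenyl]-8-(2-methylbut-3-en-2-yl)-4H-chromen-4-one | C=CC(C)(C)c1c(OCOC)cc(OCOC)c2c(=O)c(O)c(-c3ccc(OCOC)cc3)oc12 | intermediate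
17 | 3,5,7-trihydroxy-2-(4-hydroxyphenyl)-8-(2-methylbut-3-en-2-yl)-4H-chromen-4-one | C=CC(C)(C)c1c(O)cc(O)c2c(=O)c(O)c(-c3ccc(O)cc3)oc12 | target

## Step count and risk

Total step count: 11. Longest linear sequence: 9 steps (steps 1, 2, 5, 6, 7, 8, 9, 10, 11, from pyranone 1); steps 3 and 4 form the side branch to amide 9.

**Step 6 (key step).** The most likely failure is slow opening of the lactone and slow acyl transfer at the carbonyl next to the quaternary carbon. That would leave time for conjugate additions to the enone and, on work-up, for unselective ring closure of the free chalcone. The fallback takes the enone out of the fold. From pyranone 5, the dianion would be acylated with N-methoxy-N-methylacetamide to 4-hydroxy-3-(2-methylbut-3-en-2-yl)-6-(2-oxopropyl)-2H-pyran-2-one F1. The same Mg(OMe)2 fold, which can now be forced without risk to an enone, should give 1-[2,4,6-trihydroxy-3-(2-methylbut-3-en-2-yl)phenyl]ethan-1-one F2, which cannot cyclise. Acetalisation as in step 7 would give 1-[2-hydroxy-4,6-bis(methoxymethoxy)-3-(2-methylbut-3-en-2-yl)phenyl]ethan-1-one F3, and Claisen–Schmidt condensation of F3 with aldehyde 7 (KOH, EtOH) returns to the route at chalcone 13.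

**Step 7.** The most likely failure is loss of regiocontrol, either by etherification at the wrong ortho oxygen or by base-induced ring closure of the unprotected chalcone before the second acetal is on. The fallback closes the ring first and separates afterwards. Triol 12 would be heated with NaOAc in EtOH to give rac-5,7-dihydroxy-2-[4-(methoxymethoxy)phenyl]-8-(2-methylbut-3-en-2-yl)chroman-4-one F4 together with its regioisomer rac-5,7-dihydroxy-2-[4-(methoxymethoxy)phenyl]-6-(2-methylbut-3-en-2-yl)chroman-4-one F5. These would be separated by chromatography, F5 being re-equilibrated through chalcone 12 under the same base and recycled. Acetalisation of both hydroxyls of F4 (excess MOMCl, iPr2NEt, CH2Cl2, 40 °C) returns to the route at flavanone 14.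

**Step 2.** The most likely failure is further reaction of the rearranged enol if acetylation does not keep pace: the abnormal Claisen shift to the 1,2-dimethylallyl isomer, addition of O4 to the vinyl group, or cleavage of the allylic ether. The fallback builds the pyranone around a preformed quaternary carbon. Alcohol 2 and trimethyl orthoacetate (Johnson–Claisen rearrangement, propionic acid catalyst, 140 °C) would give methyl 3,3-dimethylpent-4-enoate F6. Its lithium enolate would be acetylated with N-methoxy-N-methylacetamide to methyl 2-(2-methylbut-3-en-2-yl)-3-oxobutanoate F7. The dianion of F7 (NaH, then n-BuLi) would be acetylated again at the methyl terminus to methyl 2-(2-methylbut-3-en-2-yl)-3,5-dioxohexanoate F8, and lactonisation of F8 (DBU, toluene, 110 °C) returns to the route at pyranone 5.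

**Step 10.** The most likely failure is incomplete or misdirected deprotonation (competition from C6 between two acetal oxygens, or addition of the amide base at C2), leading to low conversion. The fallback oxidises C3 at the flavanone stage. The lithium enolate of flavanone 14 (LiN(SiMe3)2, THF, −78 °C) would be hydroxylated with 2-(phenylsulfonyl)-3-phenyloxaziridine anti to the C2 aryl group to give rac-(2R,3R)-3-hydroxy-5,7-bis(methoxymethoxy)-2-[4-(methoxymethoxy)phenyl]-8-(2-methylbut-3-en-2-yl)chroman-4-one F9. Oxidation of the secondary alcohol of F9 with Dess–Martin periodinane should give flavonol 16 as the enol form of the oxidation product, so the route is rejoined at 16 and step 9 is bypassed as well.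

## Further compounds

F1 | step 6 | 4-hydroxy-3-(2-methylbut-3-en-2-yl)-6-(2-oxopropyl)-2H-pyran-2-one | C=CC(C)(C)c1c(O)cc(CC(C)=O)oc1=O
F2 | step 6 | 1-[2,4,6-trihydroxy-3-(2-methylbut-3-en-2-yl)phenyl]ethan-1-one | C=CC(C)(C)c1c(O)cc(O)c(C(C)=O)c1O
F3 | step 6 | 1-[2-hydroxy-4,6-bis(methoxymethoxy)-3-(2-methylbut-3-en-2-yl)phenyl]ethan-1-one | C=CC(C)(C)c1c(OCOC)cc(OCOC)c(C(C)=O)c1O
F4 | step 7 | rac-5,7-dihydroxy-2-[4-(methoxymethoxy)phenyl]-8-(2-methylbut-3-en-2-yl)chroman-4-one | C=CC(C)(C)c1c(O)cc(O)c2c1OC(c1ccc(OCOC)cc1)CC2=O
F5 | step 7 | rac-5,7-dihydroxy-2-[4-(methoxymethoxy)phenyl]-6-(2-methylbut-3-en-2-yl)chroman-4-one | C=CC(C)(C)c1c(O)cc2OC(c3ccc(OCOC)cc3)CC(=O)c2c1O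
F6 | step 2 | methyl 3,3-dimethylpent-4-enoate | C=CC(C)(C)CC(=O)OC
F7 | step 2 | methyl 2-(2-methylbut-3-en-2-yl)-3-oxobutanoate (racemic) | COC(=O)C(C(C)=O)C(C)(C)C=C
F8 | step 2 | methyl 2-(2-methylbut-3-en-2-yl)-3,5-dioxohexanoate (racemic) | COC(=O)C(C(=O)CC(C)=O)C(C)(C)C=C
F9 | step 10 | rac-(2R,3R)-3-hydroxy-5,7-bis(methoxymethoxy)-2-[4-(methoxymethoxy)phenyl]-8-(2-methylbut-3-en-2-yl)chroman-4-one (trans; one enantiomer drawn) | C=CC(C)(C)c1c(OCOC)cc(OCOC)c2c1O[C@H](c1ccc(OCOC)cc1)[C@@H](O)C2=O
A1 | alternative 1 | 2-(2-methylbut-3-en-2-yl)-3,5-bis(triisopropylsilyloxy)phenol | C=CC(C)(C)c1c(O)cc(O[Si](C(C)C)(C(C)C)C(C)C)cc1O[Si](C(C)C)(C(C)C)C(C)C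
A2 | alternative 1 | [(3,3-dimethylpent-4-en-1-yn-1-yl)oxy]tri(propan-2-yl)silane | C=CC(C)(C)C#CO[Si](C(C)C)(C(C)C)C(C)C
A3 | alternative 1 | 3-{[tri(propan-2-yl)silyl]oxy}cyclobut-2-en-1-one | O=C1C=C(O[Si](C(C)C)(C(C)C)C(C)C)C1
A4 | alternative 2 | 3-hydroxy-5,7-bis(methoxymethoxy)-2-[4-(methoxymethoxy)phenyl]-8-(2-methylbut-3-en-2-yl)chroman-4-one (mixture of diastereomers) | C=CC(C)(C)c1c(OCOC)cc(OCOC)c2c1OC(c1ccc(OCOC)cc1)C(O)C2=O
A5 | alternative 2 | 2-[2-formyl-3,5-bis(methoxymethoxy)-6-(2-methylbut-3-en-2-yl)phenoxy]-2-[4-(methoxymethoxy)phenyl]acetaldehyde (racemic) | C=CC(C)(C)c1c(OCOC)cc(OCOC)c(C=O)c1OC(C=O)c1ccc(OCOC)cc1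
A6 | alternative 3 | 2-(allyloxy)-1-[6-hydroxy-2,4-bis(methoxymethoxy)-3-(2-methylbut-3-en-2-yl)phenyl]ethan-1-one | C=CC(C)(C)c1c(OCOC)cc(O)c(C(=O)COCC=C)c1OCOC
A7 | alternative 3 | 3,5-bis(methoxymethoxy)-4-(2-methylbut-3-en-2-yl)-2-(trimethylsilyl)phenyl trifluoromethanesulfonate | C=CC(C)(C)c1c(OCOC)cc(OS(=O)(=O)C(F)(F)F)c([Si](C)(C)C)c1OCOC
A8 | alternative 3 | 2-(allyloxy)acetic acid | C=CCOCC(=O)O
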